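The spiro dihydropyran, ring B (O, C3′=C2′, C1′, C13, C8), is disconnected to a cyclobutanone that holds C8, C13, C1′ and the isobutyl carbon C1″. This ketone comes from a keteniminium [2+2] cycloaddition of an isovaleramide to the exocyclic methylene of a diene ester made from (−)-caryophyllene oxide. In the key step syncarpic acid condenses with the ketone. The polarised cyclobutylidene triketone then expels tertiary C8 from C1″, and an enolate oxygen recaptures it. One operation forms C1′–C2′ and O–C8, attaches ring A, and enlarges the four-membered ring by two atoms. It exploits the cation-stabilising quaternary spiro carbon C8, placed 1,3 to C1′, and cyclobutane strain.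

Key step: step 4

Numbering: caryophyllane C1–C15 (C8 spiro carbon, C13 ring B methylene, C5 carbinol carbon, C3=C4 alkene). C1′ is the ring B methine, C2′/C3′ are the enol ether carbons, C1″ is the isobutyl CH2. Ring A is the tetramethylcyclohexenedione, ring B the dihydropyran, ring C the nine-membered ring, ring D the dimethylcyclobutane.
Assumption: syncarpic acid and N,N-dimethyl-3-methylbutanamide are taken as catalogue compounds.

Step 1
Reactants: 1 (−)-caryophyllene oxide
Product: 2 (1R,3Z,5R,9S)-caryophylla-3,8(13)-dien-5-ol
Conditions: Et2AlCl, LiTMP (TMP-H, n-BuLi), toluene, 0 °C; then H2O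
Reagents that add atoms: none
Why: Aluminium amide-mediated epoxide-to-allylic-alcohol isomerisation (syn elimination); the bulky amide should remove the C3–H that lies cis to the oxirane hydrogen, the C5–O bond is untouched so C5 stays R, and the less strained Z geometry of ring C should result.

Step 2
Reactants: 2 (1R,3Z,5R,9S)-caryophylla-3,8(13)-dien-5-ol; 3 4-nitrobenzoic acid
Product: 4 (1R,3Z,5S,9S)-caryophylla-3,8(13)-dien-5-yl 4-nitrobenzoate
Conditions: 3, PPh3, DIAD, THF, 0 °C → rt
Reagents that add atoms: 4-nitrobenzoic acid (3), O=C(O)c1ccc(cc1)[N+](=O)[O-]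
Why: Mitsunobu reaction; SN2 displacement of the oxyphosphonium ion by the carboxylate inverts C5 from R to S, and the ester then serves as the protecting group.

Step 3
Reactants: 4 (1R,3Z,5S,9S)-caryophylla-3,8(13)-dien-5-yl 4-nitrobenzoate; 5 N,N-dimethyl-3-methylbutanamide
Product: 8 spiro-cyclobutanone (ring C8–C13H2–C1′(=O)–C1″H(iPr), C8–C1″ bond on the peripheral face, isopropyl anti to C9, 5S ester kept), via keteniminium triflate 6 (not isolated), via cyclobutaniminium triflate 7 (not isolated)
Conditions: 5, Tf2O, 2,4,6-collidine, ClCH2CH2Cl, 0 → 80 °C; then H2O, 40 °C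
Reagents that add atoms: N,N-dimethyl-3-methylbutanamide (5), CC(C)CC(=O)N(C)C; water, O
Why: Keteniminium–alkene [2+2] cycloaddition; the nucleophilic C13H2 terminus bonds to the central iminium carbon and C8 to the isopropyl-bearing carbon, only the unhindered 1,1-disubstituted alkene should react, attack on the open peripheral face of the exocyclic methylene sets C8, and the epimerisable α-centre settles with isopropyl anti to C9 (it is erased in step 4).

Step 4
Reactants: 8 spiro-cyclobutanone; 9 syncarpic acid (2,2,4,4-tetramethylcyclohexane-1,3,5-trione)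
Product: 11 ring B dienol ether (spiro 3,4-dihydro-2H-pyran with an (E)-2-methylpropylidene group at C1′, 8S, 5S ester kept), via cyclobutylidene triketone 10 (not isolated)
Conditions: 9, pyrrolidine (20 mol %), AcOH (20 mol %), 4 Å MS, toluene, 90 °C
Reagents that add atoms: syncarpic acid (9), CC1(C)C(=O)CC(=O)C(C)(C)C1=O
Why: Proposed new method: amine-catalysed Knoevenagel condensation (known for cyclobutanones) gives cyclobutylidene triketone 10, in which C1′ carries cyclobutyl-cation character and ring A enolate character; heterolysis of the strained C1″–C8 bond through the cyclobutyl-to-homoallyl cation manifold gives a tertiary C8 cation tethered to a cross-conjugated dienolate, and the enolate oxygen closes ring B on C8. The closest known reaction types are the Lewis-acid C2–C3 cleavage of 3-donor-substituted cyclobutanones in formal [4+2] annulations, the ring opening and cyclisation of donor–acceptor cyclobutanes, and the Cloke–Wilson rearrangement of acylcyclopropanes. Ring B closes by six-membered O-capture of the cation (the second bond of a stepwise oxa-[4+2]), whereas C-capture only regenerates 10. The C8–O stereocentre is controlled by least-motion collapse on the face from which C1″ departs, which is also the open peripheral face of ring C, so the configuration set in step 3 should be retained. The step needs cleavage of C1″–C8 rather than C13–C8, and O-capture rather than proton loss or transannular capture; the isopropyl-bearing bond is the more crowded one and leads to the trisubstituted E alkene, and the six-membered collapse should outrun attack by the ester-deactivated C3=C4 alkene.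

Step 5
Reactants: 11 ring B dienol ether
Product: 12 Tomentodione P 4-nitrobenzoate (1′S,8S,5S)
Conditions: Et3SiH, CF3CO2H, CH2Cl2, −40 °C
Reagents that add atoms: none
Why: Ionic hydrogenation; protonation of the dienol ether at C1″ gives the vinylogous oxocarbenium ion, and the silane should deliver hydride to C1′ along the pseudo-axial path of the half-chair that keeps bulky C9 pseudo-equatorial (syn to C7H2), which places the isobutyl group cis to C9 (1′S).

Step 6
Reactants: 12 Tomentodione P 4-nitrobenzoate
Product: 13 Tomentodione P
Conditions: K2CO3 (cat.), MeOH, 0 °C → rt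
Reagents that add atoms: none
Why: Base-catalysed transesterification (methanolysis) cleaves the activated aryl ester at the acyl carbon, so C5 is untouched and the hindered vinylogous ester and ketones of ring A should not be attacked.

Compound list
1 | (−)-caryophyllene oxide | C[C@@]12CC[C@@H]3[C@H](CC3(C)C)C(=C)CC[C@H]1O2 | starting material
2 | (1R,3Z,5R,9S)-caryophylla-3,8(13)-dien-5-ol | C/C1=C/C[C@@H]2[C@H](CC2(C)C)C(=C)CC[C@H]1O | intermediate
3 | 4-nitrobenzoic acid | O=C(O)c1ccc(cc1)[N+](=O)[O-] | starting material
4 | (1R,3Z,5S,9S)-caryophylla-3,8(13)-dien-5-yl 4-nitrobenzoate | C/C1=C/C[C@@H]2[C@H](CC2(C)C)C(=C)CC[C@@H]1OC(=O)c1ccc(cc1)[N+](=O)[O-] | intermediate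
5 | N,N-dimethyl-3-methylbutanamide | CC(C)CC(=O)N(C)C | starting material
6 | N,N-dimethyl-(3-methylbut-1-enylidene)ammonium triflate (keteniminium triflate, not isolated) | CC(C)C=C=[N+](C)C.[O-]S(=O)(=O)C(F)(F)F | intermediate
7 | cyclobutaniminium triflate (not isolated) | C/C1=C/C[C@@H]2[C@H](CC2(C)C)[C@]3(CC[C@@H]1OC(=O)c1ccc(cc1)[N+](=O)[O-])CC(=[N+](C)C)[C@H]3C(C)C.[O-]S(=O)(=O)C(F)(F)F | intermediate
8 | spiro-cyclobutanone | C/C1=C/C[C@@H]2[C@H](CC2(C)C)[C@]3(CC[C@@H]1OC(=O)c1ccc(cc1)[N+](=O)[O-])CC(=O)[C@H]3C(C)C | intermediate
9 | syncarpic acid | CC1(C)C(=O)CC(=O)C(C)(C)C1=O | starting material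
10 | cyclobutylidene triketone (not isolated) | C/C1=C/C[C@@H]2[C@H](CC2(C)C)[C@]3(CC[C@@H]1OC(=O)c1ccc(cc1)[N+](=O)[O-])CC(=C1C(=O)C(C)(C)C(=O)C(C)(C)C1=O)[C@H]3C(C)C | intermediate
11 | ring B dienol ether with (E)-2-methylpropylidene at C1′ | C/C1=C/C[C@@H]2[C@H](CC2(C)C)[C@]2(CC[C@@H]1OC(=O)c1ccc(cc1)[N+](=O)[O-])C/C(=C\C(C)C)C1=C(O2)C(C)(C)C(=O)C(C)(C)C1=O | intermediate
12 | Tomentodione P 4-nitrobenzoate | C/C1=C/C[C@@H]2[C@H](CC2(C)C)[C@]2(CC[C@@H]1OC(=O)c1ccc(cc1)[N+](=O)[O-])C[C@H](CC(C)C)C1=C(O2)C(C)(C)C(=O)C(C)(C)C1=O | intermediate
13 | Tomentodione P | C/C1=C/C[C@@H]2[C@H](CC2(C)C)[C@]2(CC[C@@H]1O)C[C@H](CC(C)C)C1=C(O2)C(C)(C)C(=O)C(C)(C)C1=O | target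

Total step count: 6. Longest linear sequence: 6 (1 → 2 → 4 → 8 → 11 → 12 → 13).

Steps most likely to fail

**Step 4.** The condensation may stall at the hindered ketone. The opened cation may lose a proton, or the four-membered ring may break at C13–C8 instead of closing ring B. The fallback sets out from 8 and 9 and comes back at 12. It replaces the ionic opening by a pericyclic one built from known reactions. TiCl4/pyridine Knoevenagel condensation in THF gives 10 as an isolated compound. DBU then moves the alkene into the small ring to give the 2-(cyclobut-1-enyl) triketone F1. Heating in o-xylene at 140 °C opens the C1″–C8 bond of F1 by conrotatory four-electron ring opening. Tautomerisation followed by oxa-six-electron electrocyclisation onto C8 gives the 2H-pyran F2. Ionic hydrogenation of F2 under the conditions of step 5 (protonation at C13, hydride to C1′) gives 12.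

**Step 1.** The amide may abstract a proton from the C12 methyl group instead of C3, or the elimination may give the E alkene. The fallback sets out from 1 and comes back at 8. It accepts the kinetic preference of lithium amides for the methyl group and moves the alkene later. LiNEt2 in Et2O converts 1 into the exocyclic allylic alcohol F3. Mitsunobu inversion with 3 gives the (5S)-ester F4. Keteniminium cycloaddition as in step 3, at the C8=C13 alkene that is not deactivated by the allylic ester, gives the methylene cyclobutanone F5. Radical hydrogen-atom-transfer isomerisation with Co(salen)Cl and PhSiH3 moves the C4=C12 alkene to the more stable endocyclic Z C3=C4 position and gives 8.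

**Step 5.** Hydride delivery to the planar cation may show poor facial selectivity, or the allylic ester may ionise in CF3CO2H. The fallback sets out from 11 and comes back at 12. It replaces substrate control by catalyst control. Transfer hydrogenation uses a Hantzsch ester and a chiral BINOL-derived phosphoric acid, whose phosphate pairs with the vinylogous oxocarbenium ion and selects the face. The weaker acid also spares the ester. No new compound arises.

Further compounds
F1 | step 4 | 2-(cyclobut-1-enyl) triketone | C/C1=C/C[C@@H]2[C@H](CC2(C)C)[C@]3(CC[C@@H]1OC(=O)c1ccc(cc1)[N+](=O)[O-])C=C(C1C(=O)C(C)(C)C(=O)C(C)(C)C1=O)[C@H]3C(C)C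
F2 | step 4 | 2H-pyran with isobutyl at C1′ | C/C1=C/C[C@@H]2[C@H](CC2(C)C)[C@]2(CC[C@@H]1OC(=O)c1ccc(cc1)[N+](=O)[O-])C=C(CC(C)C)C1=C(O2)C(C)(C)C(=O)C(C)(C)C1=O
F3 | step 1 | (1R,5R,9S)-caryophylla-4(12),8(13)-dien-5-ol | C=C1CC[C@@H]2[C@H](CC2(C)C)C(=C)CC[C@H]1O
F4 | step 1 | (1R,5S,9S)-caryophylla-4(12),8(13)-dien-5-yl 4-nitrobenzoate | C=C1CC[C@@H]2[C@H](CC2(C)C)C(=C)CC[C@@H]1OC(=O)c1ccc(cc1)[N+](=O)[O-]
F5 | step 1 | spiro-cyclobutanone with exocyclic C4=C12 alkene | C=C1CC[C@@H]2[C@H](CC2(C)C)[C@]3(CC[C@@H]1OC(=O)c1ccc(cc1)[N+](=O)[O-])CC(=O)[C@H]3C(C)C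
F0 | step 5 | none | none
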